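**Retrosynthetic overview**

1. 36 ⇐ 35 by α-methylenation of the C15 aldehyde (C4=C3); 35 ⇐ 33 by one acid step that removes acetonide, tert-butyl ester and dioxolane and lets the acrylic acid close the trans-fused γ-lactone on C8–OH through its C12–O acyl bond.
2. C5, C6, C7 ⇐ C6 ketone 26: the arms on C5 and C7 equilibrate to equatorial (β), hydride then adds anti to the axial C14 methyl; the arms come from enone 16 by Peterson olefination and 1,6-addition.
3. C8, C9, C10 ⇐ bridged bromolactone 6; its C8–O bond, the later ring oxygen of the target lactone, is made in the key ring closure, a catalytic enantioselective bromolactonization of achiral acid 4 (Birch reductive methylation of benzoic acid).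
4. Enabling feature: on ring C5–C10 the vinyl carbon C1 (on C10) and the lactone oxygen (on C8) are 1,3-cis, so C1 can serve at the carboxyl level as a tethered oxygen donor through a temporary 6-oxabicyclo[3.2.1]octenone; with C1 as CO2H the ring has a mirror plane through C10 and C7 that makes the C8=C9 and C5=C6 alkenes enantiotopic.
5. Ring order: carbocycle (from benzene, step 1) → temporary bridged γ-lactone (step 2, opened to the vinyl group in steps 4 and 5) → temporary acetonide (step 7) → α-methylene γ-lactone of the target (step 17).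

Key step: step 2

Remark on the chemistry (assumption): atoms carry the elemanolide numbers of the target throughout (ring C5–C10; C14 methyl β and C1=C2 vinyl α on C10; C11–C13 with C12 the lactone carbonyl; C3, C4, C15 the acrolein unit; α/β = below/above the ring drawn with C14 up); the oxygen put on C8 in step 2 stays on C8 to the end; the sense of induction of the catalyst in step 2 has to be fixed by experiment, its two pseudo-enantiomers serving mirror-image series.

Step 1
Reactants: 1 benzoic acid; 2 iodomethane
Product: 4 1-methylcyclohexa-2,5-diene-1-carboxylic acid, via dilithium enediolate 3 (not isolated)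
Conditions: Li, NH3(l)/THF, −78 °C; then MeI, −78 °C to −33 °C; NH4Cl; aq. HCl
Reagents that add atoms: iodomethane, CI
Why: Birch reduction of the benzoate gives the cross-conjugated enediolate, which is C-methylated at the ipso carbon (Birch reductive alkylation); the product is achiral, with a mirror plane through C10 and C7.

Step 2
Reactants: 4 1-methylcyclohexa-2,5-diene-1-carboxylic acid; 5 N-bromosuccinimide
Product: 6 bromolactone (8-bromo-1-methyl-6-oxabicyclo[3.2.1]oct-2-en-7-one; Br anti to the lactone bridge; O on C8α; Br on C9β)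
Conditions: (DHQD)2PHAL or (DHQ)2PHAL [hydroquinidine or hydroquinine 1,4-phthalazinediyl diether] (10 mol %, pseudo-enantiomer giving 6), N-bromosuccinimide (1.1 equiv), CHCl3/hexane 1:1, −40 °C
Reagents that add atoms: N-bromosuccinimide, O=C1CCC(=O)N1Br
Why: Catalytic enantioselective bromolactonization that desymmetrizes a prochiral 1,4-diene acid: the catalyst-bound bromenium ion adds to one of the two enantiotopic ring alkenes on the face away from the carboxyl group, and the carboxylate oxygen opens the bromiranium ion at C8 in an anti addition. The closest known reaction type is the cinchona- or amidine-catalysed desymmetrizing halolactonization of cyclohexa-2,5-diene-1-carboxylic acids, together with the iodolactonization of Birch reduction–alkylation products. The one ring closed is the five-membered lactone O–C8–C9–C10–C1(=O), formed in the 5-endo mode with respect to the C8=C9 alkene (γ-lactonization of a β,γ-unsaturated acid) and bridging C8 and C10 as a 6-oxabicyclo[3.2.1]octenone. C8 is set by the tether (oxygen necessarily cis to the acyl carbon on C10), C9 by the anti opening (bromine trans to oxygen), and C10, which becomes stereogenic only when the two alkenes are told apart, by the catalyst. The step needs enantiotopic-group selectivity, which the chiral ion pair secures, and five- over four-membered ring closure (the 4-exo β-lactone), which is secured by reversible bromiranium formation under non-basic conditions and by the strain of the fused β-lactone; a second lactonization is excluded because the carboxyl group is used up.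

Step 3
Reactants: 6 bromolactone; 7 TEMPO (2,2,6,6-tetramethylpiperidin-1-oxyl)
Product: 8 alkoxyamine lactone (1-methyl-8-[(2,2,6,6-tetramethylpiperidin-1-yl)oxy]-6-oxabicyclo[3.2.1]oct-2-en-7-one; N–O group syn to the lactone bridge; C9α)
Conditions: Bu3SnH (1.3 equiv, slow addition), TEMPO (3 equiv), PhH, 70 °C
Reagents that add atoms: TEMPO, CC1(C)CCCC(C)(C)N1[O]
Why: Tin-mediated radical debromination with nitroxide trapping (radical C–Br to C–O exchange, chosen because the bridge bromide is inert to SN2 and E2); the planar C9 radical should be trapped by TEMPO from the α face over the hydrogen-free lactone bridge, anti to the three-carbon bridge, which places the new oxygen cis to the C8 oxygen.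

Step 4
Reactants: 8 alkoxyamine lactone
Product: 9 bridged lactol (7-hydroxy analogue of 8; anomer mixture)
Conditions: iBu2AlH (1.2 equiv), CH2Cl2, −78 °C; aq. potassium sodium tartrate
Reagents that add atoms: none
Why: Partial reduction of the strained γ-lactone to the lactol (DIBAL-H lactone-to-lactol reduction), the tetrahedral aluminate being stable at −78 °C; the C9 oxygen is kept as the aminoxy ether so that no β-hydroxy aldehyde able to undergo retro-aldol cleavage appears in step 5.

Step 5
Reactants: 9 bridged lactol; 10 methyltriphenylphosphonium bromide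
Product: 11 5-ethenyl-5-methyl-6-[(2,2,6,6-tetramethylpiperidin-1-yl)oxy]cyclohex-3-en-1-ol (C8α-OH; C9α-O; vinyl α; all cis)
Conditions: Ph3PCH3Br (4 equiv), KOtBu (3.8 equiv), THF, 0 °C to 50 °C
Reagents that add atoms: methyltriphenylphosphonium bromide, C[P+](c1ccccc1)(c1ccccc1)c1ccccc1.[Br-]
Why: Wittig methylenation of the lactol through its open hydroxy aldehyde form turns the former carboxyl carbon into the C1=C2 vinyl group and frees the C8 hydroxyl; no stereocenter is touched because the aldehyde is α-quaternary.

Step 6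
Reactants: 11 alkoxyamine alcohol
Product: 12 3-ethenyl-3-methylcyclohex-4-ene-1,2-diol (cis-diol cis to the vinyl group; C8α-OH; C9α-OH)
Conditions: Zn dust, AcOH/THF/H2O 3:1:1, 60 °C
Reagents that add atoms: none
Why: Reductive N–O cleavage of the alkoxyamine with zinc in acetic acid liberates the C9 hydroxyl without touching either alkene.

Step 7
Reactants: 12 cis-diol; 13 2,2-dimethoxypropane
Product: 14 acetonide (7-ethenyl-2,2,7-trimethyl-3a,4,7,7a-tetrahydro-1,3-benzodioxole; cis-fused; vinyl cis to the ring oxygens)
Conditions: Me2C(OMe)2, pyridinium p-toluenesulfonate (cat.), CH2Cl2, rt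
Reagents that add atoms: 2,2-dimethoxypropane, COC(C)(C)OC
Why: Acid-catalysed transketalization gives the cis-fused acetonide, which masks the C8 and C9 hydroxyls together until step 17.

Step 8
Reactants: 14 acetonide; 15 tert-butyl hydroperoxide
Product: 16 enone (7-ethenyl-2,2,7-trimethyl-7,7a-dihydro-1,3-benzodioxol-4(3aH)-one; C7 ketone conjugated with C5=C6)
Conditions: Rh2(cap)4 (dirhodium tetracaprolactamate, 1 mol %), tBuOOH (70% in water, 5 equiv), K2CO3, CH2Cl2, rt
Reagents that add atoms: tert-butyl hydroperoxide, CC(C)(C)OO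
Why: Dirhodium-catalysed allylic oxidation with tert-butyl hydroperoxide converts the only allylic methylene (C7; C10 is quaternary and the vinyl group has no allylic hydrogen) into the enone carbonyl.

Step 9
Reactants: 16 enone; 17 tert-butyl (trimethylsilyl)acetate
Product: 18 dienoate (tert-butyl (E)-2-[7-ethenyl-2,2,7-trimethyl-7,7a-dihydro-1,3-benzodioxol-4(3aH)-ylidene]acetate; C5=C6–C7=C11)
Conditions: LiN(iPr)2, tert-butyl (trimethylsilyl)acetate, THF, −78 °C; then 16, −78 °C to 0 °C
Reagents that add atoms: tert-butyl (trimethylsilyl)acetate, C[Si](C)(C)CC(=O)OC(C)(C)C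
Why: Peterson olefination: 1,2-addition of the α-silyl ester enolate to the enone carbonyl (the β-carbon C5 is shielded by the quaternary C10) and syn-elimination of lithium trimethylsilanolate give the conjugated 2,4-dienoate; the alkene geometry is of no consequence.

Step 10
Reactants: 18 dienoate; 19 (1,3-dioxolan-2-ylmethyl)magnesium bromide
Product: 20 β,γ-unsaturated ester (tert-butyl 2-[6-(1,3-dioxolan-2-ylmethyl)-7-ethenyl-2,2,7-trimethyl-3a,6,7,7a-tetrahydro-1,3-benzodioxol-4-yl]acetate; C6=C7 alkene; C5 epimers)
Conditions: (1,3-dioxolan-2-ylmethyl)MgBr (2 equiv), CuBr·SMe2 (10 mol %), THF, −78 °C to −30 °C; aq. NH4Cl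
Reagents that add atoms: (1,3-dioxolan-2-ylmethyl)magnesium bromide, Br[Mg]CC1OCCO1
Why: Copper-catalysed 1,6-conjugate addition of the Grignard reagent to the dienoate (the β-carbon C7 is fully substituted) puts the masked acetaldehyde arm on C5, and kinetic α-protonation of the dienolate leaves the C6=C7 alkene; C5 forms as an epimer mixture that is corrected in step 13.

Step 11
Reactants: 20 β,γ-unsaturated ester; 21 3-chloroperbenzoic acid
Product: 23 γ-hydroxy enoate (C6-OH; C7=C11 conjugated with the tert-butyl ester; C5 and C6 epimers; E/Z mixture), via epoxide 22 (not isolated)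
Conditions: mCPBA (1.1 equiv), NaHCO3, CH2Cl2, 0 °C; then DBU (1.5 equiv), CH2Cl2, rt
Reagents that add atoms: 3-chloroperbenzoic acid, OOC(=O)c1cccc(Cl)c1
Why: Prilezhaev epoxidation is selective for the trisubstituted C6=C7 alkene over the monosubstituted vinyl group, and base-induced E1cB opening of the β,γ-epoxy ester then gives the γ-hydroxy enoate with oxygen on C6; the tert-butyl ester suppresses butenolide formation, and the C6 configuration is irrelevant because C6 is oxidized next.

Step 12
Reactants: 23 γ-hydroxy enoate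
Product: 24 γ-keto enoate (C6 ketone conjugated with C7=C11; C5 epimers)
Conditions: Dess–Martin periodinane, NaHCO3, CH2Cl2, 0 °C to rt
Reagents that add atoms: none
Why: Dess–Martin oxidation of the allylic secondary alcohol gives the C6 ketone under buffered, non-basic conditions.

Step 13
Reactants: 24 γ-keto enoate
Product: 26 γ-keto ester (tert-butyl 2-[6-(1,3-dioxolan-2-ylmethyl)-7-ethenyl-2,2,7-trimethyl-5-oxohexahydro-1,3-benzodioxol-4-yl]acetate; C5β and C7β arms; both equatorial), via epimer mixture 25 (not isolated)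
Conditions: Zn dust, AcOH, rt; filter; then DBU (0.2 equiv), CH2Cl2, rt
Reagents that add atoms: none
Why: Zinc in acetic acid reduces the electron-poor C7=C11 alkene of the ene-1,4-dicarbonyl unit (dissolving-metal conjugate reduction), and base then equilibrates both α-carbons of the C6 ketone under thermodynamic control: with C8, C9 and C10 fixed, the chair with equatorial C8–O and axial C9–O forbids α-axial arms (syn-axial to C9–O), while the flipped chair suffers a syn-axial C8–O/vinyl clash, so both arms settle equatorial and β.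

Step 14
Reactants: 26 γ-keto ester
Product: 27 C6β alcohol (5-hydroxy analogue of 26; OH axial; cis to both arms)
Conditions: NaBH4, MeOH/CH2Cl2, −40 °C
Reagents that add atoms: none
Why: Substrate-controlled hydride reduction of the ketone: axial attack is blocked by the 1,3-syn-axial C14 methyl on C10, so hydride enters equatorially from the α face and the C6 hydroxyl is formed axial and β.

Step 15
Reactants: 27 C6β alcohol; 28 N,N-dimethylmethyleneiminium iodide (Eschenmoser's salt); 2 iodomethane
Product: 31 acrylate (tert-butyl 2-substituted prop-2-enoate; C11=C13 in place; C6β-OH free), via Mannich base 29 (not isolated), via methiodide 30 (not isolated)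
Conditions: LiN(iPr)2 (3.2 equiv), THF, −78 °C; [Me2N=CH2]I, −78 °C to 0 °C; then MeI, MeOH, rt; then aq. NaHCO3, EtOAc, rt
Reagents that add atoms: N,N-dimethylmethyleneiminium iodide, C=[N+](C)C.[I-]
Why: α-Methylenation of the ester through its lithium enolate (Mannich reaction with Eschenmoser's salt, N-methylation and elimination of trimethylamine); the C6 lithium alkoxide should not attack the tert-butyl ester at −78 °C because tert-butoxide is a poor leaving group, and no stereocenter is touched.

Step 16
Reactants: 31 acrylate; 32 angelic acid ((Z)-2-methylbut-2-enoic acid)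
Product: 33 C6β angelate (fully protected precursor: acetonide; dioxolane; tert-butyl acrylate)
Conditions: angelic acid, 2,4,6-trichlorobenzoyl chloride, Et3N, PhMe, rt; then 31, 4-(dimethylamino)pyridine, 80 °C
Reagents that add atoms: angelic acid, C/C=C(/C)C(=O)O
Why: Yamaguchi esterification of the hindered axial C6 hydroxyl with the mixed anhydride of angelic acid, a protocol chosen because it keeps the (Z)-geometry of the angelate.

Step 17
Reactants: 33 C6β angelate; 34 water
Product: 35 aldehyde lactone (6β-angeloyloxy-9α-hydroxy-8α,12-olide with C11=C13; C5 bears CH2–CHO)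
Conditions: CF3CO2H/CH2Cl2/H2O 10:10:1, 0 °C to rt
Reagents that add atoms: water, O
Why: Acid-mediated global unmasking: hydrolysis of acetonide and dioxolane, cleavage of the tert-butyl ester and spontaneous lactonization of the acrylic acid onto the equatorial C8 hydroxyl to the trans-fused γ-lactone (the axial C9 hydroxyl cannot reach C12 and the C6 oxygen is acylated).

Step 18
Reactants: 35 aldehyde lactone; 28 N,N-dimethylmethyleneiminium iodide (Eschenmoser's salt)
Product: 36 target (6β-angeloyloxy-9α-hydroxy-15-oxoelema-1,3,11(13)-trien-12,8α-olide)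
Conditions: [Me2N=CH2]I (3 equiv), Et3N (5 equiv), CH2Cl2, rt
Reagents that add atoms: N,N-dimethylmethyleneiminium iodide, C=[N+](C)C.[I-]
Why: Mannich reaction of the aldehyde with Eschenmoser's salt followed by amine-induced elimination (α-methylenation of an aldehyde) creates the C4=C3 methylene next to the C15 aldehyde under conditions that leave lactone, angelate and the free hydroxyl untouched.

**Compound list**

1 | benzoic acid | OC(=O)c1ccccc1 | starting material
2 | iodomethane | CI | starting material
3 | dilithium enediolate of 1,4-dihydrobenzoic acid | [Li+].[Li+].[O-]C([O-])=C1C=CCC=C1 | intermediate (not isolated)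
4 | 1-methylcyclohexa-2,5-diene-1-carboxylic acid (achiral) | CC1(C=CCC=C1)C(=O)O | intermediate
5 | N-bromosuccinimide | O=C1CCC(=O)N1Br | starting material
6 | 8-bromo-1-methyl-6-oxabicyclo[3.2.1]oct-2-en-7-one, Br anti to the lactone bridge (O on C8α, Br on C9β, methyl on C10β) | C[C@@]12C=CC[C@@H](OC1=O)[C@@H]2Br | intermediate
7 | TEMPO (2,2,6,6-tetramethylpiperidin-1-oxyl) | CC1(C)CCCC(C)(C)N1[O] | starting material
8 | 1-methyl-8-[(2,2,6,6-tetramethylpiperidin-1-yl)oxy]-6-oxabicyclo[3.2.1]oct-2-en-7-one, N–O group syn to the lactone bridge (C9α) | C[C@@]12C=CC[C@@H](OC1=O)[C@H]2ON3C(C)(C)CCCC3(C)C | intermediate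
9 | bridged lactol of 8 (7-hydroxy, anomer mixture) | C[C@@]12C=CC[C@@H](OC1O)[C@H]2ON3C(C)(C)CCCC3(C)C | intermediate
10 | methyltriphenylphosphonium bromide | C[P+](c1ccccc1)(c1ccccc1)c1ccccc1.[Br-] | starting material
11 | 5-ethenyl-5-methyl-6-[(2,2,6,6-tetramethylpiperidin-1-yl)oxy]cyclohex-3-en-1-ol, OH, N–O oxygen and vinyl all cis (C8α, C9α, vinyl α) | C=C[C@]1(C)[C@H](ON2C(C)(C)CCCC2(C)C)[C@H](O)CC=C1 | intermediate
12 | 3-ethenyl-3-methylcyclohex-4-ene-1,2-diol, cis-diol cis to vinyl (C8α-OH, C9α-OH) | C=C[C@]1(C)[C@H](O)[C@H](O)CC=C1 | intermediate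
13 | 2,2-dimethoxypropane | COC(C)(C)OC | starting material
14 | 7-ethenyl-2,2,7-trimethyl-3a,4,7,7a-tetrahydro-1,3-benzodioxole, cis-fused acetonide, vinyl cis to the ring oxygens | C=C[C@]1(C)[C@@H]2OC(C)(C)O[C@@H]2CC=C1 | intermediate
15 | tert-butyl hydroperoxide | CC(C)(C)OO | starting material
16 | 7-ethenyl-2,2,7-trimethyl-7,7a-dihydro-1,3-benzodioxol-4(3aH)-one (C7 ketone, C5=C6) | C=C[C@]1(C)[C@@H]2OC(C)(C)O[C@@H]2C(=O)C=C1 | intermediate
17 | tert-butyl (trimethylsilyl)acetate | C[Si](C)(C)CC(=O)OC(C)(C)C | starting material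
18 | tert-butyl (E)-2-[7-ethenyl-2,2,7-trimethyl-7,7a-dihydro-1,3-benzodioxol-4(3aH)-ylidene]acetate | C=C[C@]1(C)[C@@H]2OC(C)(C)O[C@@H]2/C(=C/C(=O)OC(C)(C)C)C=C1 | intermediate
19 | (1,3-dioxolan-2-ylmethyl)magnesium bromide | Br[Mg]CC1OCCO1 | starting material
20 | tert-butyl 2-[6-(1,3-dioxolan-2-ylmethyl)-7-ethenyl-2,2,7-trimethyl-3a,6,7,7a-tetrahydro-1,3-benzodioxol-4-yl]acetate (C6=C7; C5 epimers, center left open) | C=C[C@]1(C)[C@@H]2OC(C)(C)O[C@@H]2C(CC(=O)OC(C)(C)C)=CC1CC1OCCO1 | intermediate
21 | 3-chloroperbenzoic acid | OOC(=O)c1cccc(Cl)c1 | starting material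
22 | C6–C7 epoxide of 20 (epimers) | C=C[C@]1(C)[C@@H]2OC(C)(C)O[C@@H]2C3(CC(=O)OC(C)(C)C)OC3C1CC1OCCO1 | intermediate (not isolated)
23 | γ-hydroxy enoate: tert-butyl 2-[6-(1,3-dioxolan-2-ylmethyl)-7-ethenyl-5-hydroxy-2,2,7-trimethyltetrahydro-1,3-benzodioxol-4(3aH)-ylidene]acetate (C5, C6 epimers; E/Z mixture) | C=C[C@]1(C)[C@@H]2OC(C)(C)O[C@@H]2C(=CC(=O)OC(C)(C)C)C(O)C1CC1OCCO1 | intermediate
24 | γ-keto enoate: 5-oxo analogue of 23 (C5 epimers; E/Z mixture) | C=C[C@]1(C)[C@@H]2OC(C)(C)O[C@@H]2C(=CC(=O)OC(C)(C)C)C(=O)C1CC1OCCO1 | intermediate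
25 | γ-keto ester, mixture of C5 and C7 epimers | C=C[C@]1(C)[C@@H]2OC(C)(C)O[C@@H]2C(CC(=O)OC(C)(C)C)C(=O)C1CC1OCCO1 | intermediate (not isolated)
26 | tert-butyl 2-[6-(1,3-dioxolan-2-ylmethyl)-7-ethenyl-2,2,7-trimethyl-5-oxohexahydro-1,3-benzodioxol-4-yl]acetate, arms on C5 and C7 both β (equatorial) | C=C[C@]1(C)[C@@H]2OC(C)(C)O[C@@H]2[C@@H](CC(=O)OC(C)(C)C)C(=O)[C@H]1CC1OCCO1 | intermediate
27 | C6β (axial) alcohol of 26 | C=C[C@]1(C)[C@@H]2OC(C)(C)O[C@@H]2[C@@H](CC(=O)OC(C)(C)C)[C@@H](O)[C@H]1CC1OCCO1 | intermediate
28 | N,N-dimethylmethyleneiminium iodide (Eschenmoser's salt) | C=[N+](C)C.[I-] | starting material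
29 | Mannich base of 27 (C11–CH2NMe2, C11 epimers) | C=C[C@]1(C)[C@@H]2OC(C)(C)O[C@@H]2[C@@H](C(CN(C)C)C(=O)OC(C)(C)C)[C@@H](O)[C@H]1CC1OCCO1 | intermediate (not isolated)
30 | methiodide of 29 | C=C[C@]1(C)[C@@H]2OC(C)(C)O[C@@H]2[C@@H](C(C[N+](C)(C)C)C(=O)OC(C)(C)C)[C@@H](O)[C@H]1CC1OCCO1.[I-] | intermediate (not isolated)
31 | acrylate: tert-butyl 2-[6-(1,3-dioxolan-2-ylmethyl)-7-ethenyl-5-hydroxy-2,2,7-trimethylhexahydro-1,3-benzodioxol-4-yl]prop-2-enoate (C6β-OH) | C=C[C@]1(C)[C@@H]2OC(C)(C)O[C@@H]2[C@@H](C(=C)C(=O)OC(C)(C)C)[C@@H](O)[C@H]1CC1OCCO1 | intermediate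
32 | angelic acid ((Z)-2-methylbut-2-enoic acid) | C/C=C(/C)C(=O)O | starting material
33 | C6β angelate of 31 | C=C[C@]1(C)[C@@H]2OC(C)(C)O[C@@H]2[C@@H](C(=C)C(=O)OC(C)(C)C)[C@@H](OC(=O)/C(C)=C\C)[C@H]1CC1OCCO1 | intermediate
34 | water | O | starting material
35 | aldehyde lactone: 6β-angeloyloxy-9α-hydroxy-8α,12-olide with C11=C13, C5 carrying CH2–CHO | C=C[C@]1(C)[C@H](O)[C@@H]2OC(=O)C(=C)[C@H]2[C@@H](OC(=O)/C(C)=C\C)[C@H]1CC=O | intermediate
36 | CNP0277836.2, 6β-angeloyloxy-9α-hydroxy-15-oxoelema-1,3,11(13)-trien-12,8α-olide | C=C[C@]1(C)[C@H](O)[C@@H]2OC(=O)C(=C)[C@H]2[C@@H](OC(=O)/C(C)=C\C)[C@H]1C(=C)C=O | target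

**Step count**

Total steps: 18. Longest linear sequence: 18 steps (fully linear from benzoic acid).

**Steps most likely to fail**

Step 2. Discrimination of the enantiotopic alkenes may be insufficient, or the ring may close in the four-membered mode. The fallback sets out from 4 and uses auxiliary control instead of catalysis. Acid 4 is converted with (COCl)2 and catalytic DMF into the acid chloride F1. F1 is coupled (Et3N, CH2Cl2) with trans-2,5-bis(methoxymethyl)pyrrolidine (using the enantiomer that gives iodolactone F3) to the C2-symmetric amide F2. Iodolactonization of F2 under equilibrating conditions (I2, THF/H2O, rt) lets the amide oxygen close the five-membered ring with diastereotopic-alkene selection by the auxiliary. Hydrolysis of the iminium lactone releases the auxiliary and the iodolactone F3 (iodo analogue of 6). F3 is submitted to the radical exchange of step 3 (Bu3SnH, TEMPO) and comes back to the route at 8.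

Step 3. Facial selectivity in the trapping of the C9 radical may be poor. The fallback sets out from 11, taken as its C9 epimer mixture, and sets C9 by hydride instead. The C8 hydroxyl is silylated (TBSOTf, 2,6-lutidine) to the silyl ether F4. The N–O bond is cleaved (Zn, AcOH) to the alcohol F5. Dess–Martin oxidation gives the ketone F6. Reduction with LiBH(sBu)3 at −78 °C should deliver hydride equatorially, as with ketones flanked by a quaternary carbon bearing an axial methyl, to give the axial 9α-alcohol F7. Fluoride (Bu4NF, THF) removes the silyl group and the sequence comes back at 12.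

Step 15. The free C6 alkoxide may cause lactonization onto the ester or incomplete enolization. The fallback sets out from 27 and uses hydroxymethylation and dehydration on a protected substrate. The C6 hydroxyl is protected (Et3SiOTf, 2,6-lutidine) as the triethylsilyl ether F8. The ester enolate (LiN(iPr)2, −78 °C) is hydroxymethylated with monomeric formaldehyde to the β-hydroxy ester F9. Mesylation (MsCl, Et3N) gives the mesylate F10, and DBU eliminates it to the acrylate silyl ether F11. HF·pyridine in THF removes the silyl group and the sequence comes back at 31.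

Further compounds
F1 | step 2 | 1-methylcyclohexa-2,5-diene-1-carbonyl chloride | CC1(C=CCC=C1)C(=O)Cl
F2 | step 2 | [trans-2,5-bis(methoxymethyl)pyrrolidin-1-yl](1-methylcyclohexa-2,5-dien-1-yl)methanone (one enantiomer; auxiliary drawn without its configuration) | COCC1CCC(COC)N1C(=O)C1(C)C=CCC=C1
F3 | step 2 | 8-iodo-1-methyl-6-oxabicyclo[3.2.1]oct-2-en-7-one, iodine anti to the lactone bridge | C[C@@]12C=CC[C@@H](OC1=O)[C@@H]2I
F4 | step 3 | tert-butyldimethylsilyl ether of 11 at the C8 oxygen (C9 epimers) | C=C[C@]1(C)C(ON2C(C)(C)CCCC2(C)C)[C@H](O[Si](C)(C)C(C)(C)C)CC=C1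
F5 | step 3 | 6-(tert-butyldimethylsilyloxy)-2-ethenyl-2-methylcyclohex-3-en-1-ol (C9 epimers) | C=C[C@]1(C)C(O)[C@H](O[Si](C)(C)C(C)(C)C)CC=C1
F6 | step 3 | 6-(tert-butyldimethylsilyloxy)-2-ethenyl-2-methylcyclohex-3-en-1-one (C9 ketone) | C=C[C@]1(C)C(=O)[C@H](O[Si](C)(C)C(C)(C)C)CC=C1
F7 | step 3 | 9α-alcohol: 6-(tert-butyldimethylsilyloxy)-2-ethenyl-2-methylcyclohex-3-en-1-ol, OH cis to the silyloxy group and to vinyl | C=C[C@]1(C)[C@H](O)[C@H](O[Si](C)(C)C(C)(C)C)CC=C1
F8 | step 15 | triethylsilyl ether of 27 at the C6 oxygen | C=C[C@]1(C)[C@@H]2OC(C)(C)O[C@@H]2[C@@H](CC(=O)OC(C)(C)C)[C@@H](O[Si](CC)(CC)CC)[C@H]1CC1OCCO1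
F9 | step 15 | α-(hydroxymethyl) ester of F8 (C11 epimers) | C=C[C@]1(C)[C@@H]2OC(C)(C)O[C@@H]2[C@@H](C(CO)C(=O)OC(C)(C)C)[C@@H](O[Si](CC)(CC)CC)[C@H]1CC1OCCO1
F10 | step 15 | mesylate of F9 | C=C[C@]1(C)[C@@H]2OC(C)(C)O[C@@H]2[C@@H](C(COS(C)(=O)=O)C(=O)OC(C)(C)C)[C@@H](O[Si](CC)(CC)CC)[C@H]1CC1OCCO1
F11 | step 15 | triethylsilyl ether of 31 | C=C[C@]1(C)[C@@H]2OC(C)(C)O[C@@H]2[C@@H](C(=C)C(=O)OC(C)(C)C)[C@@H](O[Si](CC)(CC)CC)[C@H]1CC1OCCO1
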